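**Plan**
- Retrosynthesis: remove the C15 silyl ether and the C6/C7 esters, take the 6β,7α-diol back to a labd-8-en-6-one (C7 hydroxylation, C6 reduction), cut C12–C13 (B-alkyl Suzuki), then C7–C8 and C9–C10 together ([4+2]), then C5–C6 (Stille).
- Enabling feature: the tetrasubstituted C8=C9 alkene of ring B, flanked by C7 and the quaternary C10, is the 2π unit of a [4+2] with the diene C7=C6–C5=C10; the C5=C10 bond of that diene lies in ring A and its C6 ethoxy group is the latent C6 oxygen.
- Forward: ring A comes from (4R,6R)-actinol (three steps to the 2-ethoxydiene); ring B is closed by a nickel-catalysed [4+2] with pent-1-en-3-yne; the vinyl group of the enyne steers the regiochemistry and then carries the side chain (hydroboration/Suzuki with an (E)-vinyl iodide); ring B is oxygenated last.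
- Stereochemistry: C2 from actinol; C10 from ring A control in the cycloaddition; C5 by α-face protonation to the trans-fused ketone; C7 by α-face enolate hydroxylation; C6 by α-face hydride delivery; C13=C14 (E) by syn-hydrozirconation.

Key step: step 5

Remark: labdane numbering is used for the bicyclic compounds (ring A = C1–C5 and C10, ring B = C5–C10, C17 = methyl on C8, C20 = methyl on C10, C11–C16 = side chain); β is the face of the C20 methyl.
Remark: (4R,6R)-actinol 1 is taken as the commercial enantiopure source of C2; its second stereocentre is erased in step 2, so either C6 epimer would serve.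

**Route**

Step 1
Reactants: 1 (4R,6R)-4-hydroxy-2,2,6-trimethylcyclohexan-1-one
Product: 2 (1R,3R)-3,5,5-trimethyl-4-oxocyclohexyl acetate
Conditions: Ac2O (1.5 equiv), pyridine, DMAP (5 mol %), CH2Cl2, 0 °C to rt
Reagents that add atoms: acetic anhydride CC(=O)OC(C)=O
Why: DMAP-catalysed esterification of the unhindered secondary alcohol installs the C2 acetate of the target at the outset, so no protecting group is needed at this oxygen.

Step 2
Reactants: 2 (1R,3R)-3,5,5-trimethyl-4-oxocyclohexyl acetate
Product: 3 (1R)-3,5,5-trimethyl-4-[(trifluoromethylsulfonyl)oxy]cyclohex-3-en-1-yl acetate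
Conditions: Tf2O (1.3 equiv), 2,6-di-tert-butyl-4-methylpyridine (1.5 equiv), CH2Cl2, 0 °C to rt
Reagents that add atoms: trifluoromethanesulfonic anhydride O=S(=O)(OS(=O)(=O)C(F)(F)F)C(F)(F)F
Why: Enol triflate formation with a hindered pyridine base tolerates the acetate, and the ketone can enolise only toward its methyl-bearing α-carbon because the other α-carbon is quaternary, so one regioisomer should form.

Step 3
Reactants: 3 (1R)-3,5,5-trimethyl-4-[(trifluoromethylsulfonyl)oxy]cyclohex-3-en-1-yl acetate; 4 tributyl(1-ethoxyvinyl)stannane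
Product: 5 (1R)-4-(1-ethoxyvinyl)-3,5,5-trimethylcyclohex-3-en-1-yl acetate
Conditions: Pd(PPh3)4 (5 mol %), LiCl (3 equiv), CuI (10 mol %), THF, 65 °C; chromatography on Et3N-deactivated silica
Reagents that add atoms: none
Why: Stille coupling of the hindered cyclohexenyl triflate with an α-alkoxyvinylstannane should give the acid-sensitive 2-ethoxy-1,3-diene, whose two new carbons become C6 and C7.

Step 4
Reactants: 6 prop-1-yn-1-ylmagnesium bromide; 7 bromoethene
Product: 8 pent-1-en-3-yne
Conditions: Pd(PPh3)4 (2 mol %), THF, 0 °C to rt; product distilled and used as a titrated THF solution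
Reagents that add atoms: none
Why: Palladium-catalysed Kumada-type coupling of an alkynyl Grignard reagent with a vinyl halide is a standard route to conjugated enynes.

Step 5
Reactants: 5 (1R)-4-(1-ethoxyvinyl)-3,5,5-trimethylcyclohex-3-en-1-yl acetate; 8 pent-1-en-3-yne
Product: 9 2α-acetoxy-6-ethoxy-13,14,15,16-tetranorlabda-5,8,11-triene (ring B a cyclohexa-1,4-diene with the C17 methyl on C8 and a vinyl group on C9; C20 methyl β)
Conditions: Ni(cod)2 (10 mol %), P(O-2-biphenylyl)3 (30 mol %), THF, 25 to 45 °C, 8 (2 equiv) added by syringe pump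
Reagents that add atoms: none
Why: Proposed new method: zerovalent nickel should bind the s-cis 2-ethoxydiene of 5 (C7=C6–C5=C10) together with the alkyne of 8 and couple them oxidatively, joining the unhindered C7 methylene to the methyl-bearing alkyne carbon C8 to give a nickelacycle that holds C9 as a vinyl ligand and C6–C5–C10 as an η3-allyl ligand, and reductive elimination at C10 then forms the C9–C10 bond and the quaternary centre. The closest known reaction types are the Ni(cod)2/phosphite-catalysed [4+2] cycloaddition of 1,3-dienes with unactivated alkynes, established in the intramolecular sense, and the thermal Diels–Alder reaction of 1-vinyl-2,6,6-trimethylcyclohexenes with acetylenic esters, which shows that this diene terminus can form a quaternary carbon. Ring B is the only ring closed, as a cyclohexa-1,4-diene by an intermolecular, diene-suprafacial [4+2] closure through a seven-membered nickelacycle. The only new stereocentre, C10, is controlled by ring A: with the C2 acetate pseudoequatorial the pseudoaxial C4 methyl shields the β face of C10, so nickel and the enyne should engage the α face and the C20 methyl should end β, trans to the acetate. The step needs regioselectivity in the alkyne, and the conjugated vinyl group of 8 secures it, because 1,3-enynes form the new C–C bond at the alkyne carbon distal to the alkene in nickel-mediated oxidative couplings while the alkene stays on the metal, and the ethoxy donor makes C7 the reacting diene terminus. It also needs cross- over homo-coupling of 8, which slow addition of 8 to the diene–catalyst solution should favour.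

Step 6
Reactants: 10 but-2-yn-1-ol
Product: 11 tert-butyl(but-2-yn-1-yloxy)diphenylsilane
Conditions: tert-butyl(chloro)diphenylsilane (1.1 equiv), imidazole (2 equiv), DMF, rt
Reagents that add atoms: tert-butyl(chloro)diphenylsilane CC(C)(C)[Si](Cl)(c1ccccc1)c1ccccc1
Why: Silylation of a primary alcohol gives an ether that should survive the later basic, acidic and hydride steps and is removable by fluoride at the end.

Step 7
Reactants: 11 tert-butyl(but-2-yn-1-yloxy)diphenylsilane
Product: 13 (E)-tert-butyl[(3-iodobut-2-en-1-yl)oxy]diphenylsilane, via vinylzirconocene chloride 12 (not isolated)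
Conditions: Cp2Zr(H)Cl (1.5 equiv), THF, 50 °C; then I2, 0 °C
Reagents that add atoms: iodine II
Why: syn-Hydrozirconation under equilibrating conditions should place zirconium on the less hindered methyl-bearing alkyne carbon, and iodinolysis with retention then gives the (E)-iodide that fixes the C13=C14 geometry (hydrozirconation–iodination).

Step 8
Reactants: 9 2α-acetoxy-6-ethoxy-13,14,15,16-tetranorlabda-5,8,11-triene; 13 (E)-tert-butyl[(3-iodobut-2-en-1-yl)oxy]diphenylsilane
Product: 15 2α-acetoxy-15-(tert-butyldiphenylsilyloxy)-6-ethoxylabda-5,8,13E-triene, via B-alkyl-9-BBN borane 14 (not isolated)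
Conditions: 9-BBN (1.2 equiv), THF, rt; then 13, Pd(dppf)Cl2 (5 mol %), AsPh3 (10 mol %), Cs2CO3 (2 equiv), DMF/H2O, rt
Reagents that add atoms: none
Why: 9-BBN should hydroborate only the monosubstituted C11=C12 alkene (boron on C12), and B-alkyl Suzuki–Miyaura coupling with retention of the iodide geometry then forms C12–C13 while the tetrasubstituted alkenes, enol ether, acetate and silyl ether stay untouched.

Step 9
Reactants: 15 2α-acetoxy-15-(tert-butyldiphenylsilyloxy)-6-ethoxylabda-5,8,13E-triene
Product: 16 2α-acetoxy-15-(tert-butyldiphenylsilyloxy)labda-8,13E-dien-6-one (5α-H, trans-fused)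
Conditions: 0.5 M aqueous HCl, THF, 0 °C to rt
Reagents that add atoms: water O
Why: Acid hydrolysis of the enol ether protonates C5 on the α face, away from the C20 methyl, and releases ethanol to give the trans-fused β,γ-unsaturated ketone, which should also be the thermodynamic C5 epimer under these conditions.

Step 10
Reactants: 16 2α-acetoxy-15-(tert-butyldiphenylsilyloxy)labda-8,13E-dien-6-one
Product: 18 2α-acetoxy-15-(tert-butyldiphenylsilyloxy)-7α-hydroxylabda-8,13E-dien-6-one, via sodium dienolate 17 (not isolated)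
Conditions: NaN(SiMe3)2 (1.15 equiv), THF, −78 °C; 2-(phenylsulfonyl)-3-phenyloxaziridine (1.3 equiv), −78 °C; aqueous NH4Cl
Reagents that add atoms: 2-(phenylsulfonyl)-3-phenyloxaziridine O=S(=O)(N1OC1c1ccccc1)c1ccccc1
Why: Kinetic deprotonation at the doubly activated allylic C7 rather than the hindered tertiary C5 gives the dienolate, which the N-sulfonyloxaziridine should hydroxylate at C7 by axial attack on the α face, opposite the β-methyls on C10 and C4, while the side-chain alkene is inert to this oxidant (enolate hydroxylation).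

Step 11
Reactants: 18 2α-acetoxy-15-(tert-butyldiphenylsilyloxy)-7α-hydroxylabda-8,13E-dien-6-one
Product: 19 2α-acetoxy-15-(tert-butyldiphenylsilyloxy)labda-8,13E-diene-6β,7α-diol
Conditions: NaBH4, MeOH/THF, −20 to 0 °C
Reagents that add atoms: none
Why: Borohydride reduction should deliver hydride to the α face of the C6 carbonyl because the β face is blocked by the syn-axial C20 and C4 methyls, giving the axial 6β-alcohol while the acetate survives at low temperature.

Step 12
Reactants: 19 2α-acetoxy-15-(tert-butyldiphenylsilyloxy)labda-8,13E-diene-6β,7α-diol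
Product: 20 2α,7α-diacetoxy-15-(tert-butyldiphenylsilyloxy)labda-8,13E-dien-6β-ol
Conditions: Ac2O (1.2 equiv), pyridine, DMAP (5 mol %), CH2Cl2, 0 °C
Reagents that add atoms: acetic anhydride CC(=O)OC(C)=O
Why: The allylic 7α-hydroxyl is far more accessible than the 6β-hydroxyl, which is 1,3-diaxial to two methyl groups, so limiting anhydride should acetylate O7 only, and the trans-diaxial arrangement excludes acyl migration (selective esterification).

Step 13
Reactants: 20 2α,7α-diacetoxy-15-(tert-butyldiphenylsilyloxy)labda-8,13E-dien-6β-ol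
Product: 21 2α,7α-diacetoxy-15-(tert-butyldiphenylsilyloxy)-6β-(3-methylbutanoyloxy)labda-8,13E-diene
Conditions: 3-methylbutanoyl chloride (3 equiv), DMAP (3 equiv), pyridine, CH2Cl2, 40 °C
Reagents that add atoms: 3-methylbutanoyl chloride CC(C)CC(Cl)=O
Why: Forced DMAP-mediated acylation with the acid chloride should esterify the hindered axial 6β-alcohol, the only free hydroxyl left.

Step 14
Reactants: 21 2α,7α-diacetoxy-15-(tert-butyldiphenylsilyloxy)-6β-(3-methylbutanoyloxy)labda-8,13E-diene
Product: 22 2α,7α-diacetoxy-6β-(3-methylbutanoyloxy)labda-8,13E-dien-15-ol (CNP0257091.1)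
Conditions: HF·pyridine, pyridine/THF, 0 °C to rt
Reagents that add atoms: none
Why: Buffered fluoride cleavage of the primary silyl ether should leave the three esters and the allylic acetate untouched (desilylation).

**Compound list**

1 | (4R,6R)-4-hydroxy-2,2,6-trimethylcyclohexan-1-one (actinol) | O=C1C(C)(C)C[C@H](O)C[C@H]1C | starting material
2 | (1R,3R)-3,5,5-trimethyl-4-oxocyclohexyl acetate | O=C1C(C)(C)C[C@H](OC(C)=O)C[C@H]1C | intermediate
3 | (1R)-3,5,5-trimethyl-4-[(trifluoromethylsulfonyl)oxy]cyclohex-3-en-1-yl acetate | CC1=C(OS(=O)(=O)C(F)(F)F)C(C)(C)C[C@H](OC(C)=O)C1 | intermediate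
4 | tributyl(1-ethoxyvinyl)stannane | CCCC[Sn](CCCC)(CCCC)C(=C)OCC | starting material
5 | (1R)-4-(1-ethoxyvinyl)-3,5,5-trimethylcyclohex-3-en-1-yl acetate | CC1=C(C(=C)OCC)C(C)(C)C[C@H](OC(C)=O)C1 | intermediate
6 | prop-1-yn-1-ylmagnesium bromide | CC#C[Mg]Br | starting material
7 | bromoethene | C=CBr | starting material
8 | pent-1-en-3-yne | CC#CC=C | intermediate
9 | 2α-acetoxy-6-ethoxy-13,14,15,16-tetranorlabda-5,8,11-triene | CC(=O)O[C@H]1CC(C)(C)C2=C(OCC)CC(C)=C(C=C)[C@@]2(C)C1 | intermediate
10 | but-2-yn-1-ol | CC#CCO | starting material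
11 | tert-butyl(but-2-yn-1-yloxy)diphenylsilane | CC#CCO[Si](c1ccccc1)(c1ccccc1)C(C)(C)C | intermediate
12 | (E)-[4-(tert-butyldiphenylsilyloxy)but-2-en-2-yl]zirconocene chloride | C/C(=C\CO[Si](c1ccccc1)(c1ccccc1)C(C)(C)C)[Zr](Cl)(C1C=CC=C1)C1C=CC=C1 | intermediate
13 | (E)-tert-butyl[(3-iodobut-2-en-1-yl)oxy]diphenylsilane | C/C(I)=C\CO[Si](c1ccccc1)(c1ccccc1)C(C)(C)C | intermediate
14 | 9-(2α-acetoxy-6-ethoxy-13,14,15,16-tetranorlabda-5,8-dien-12-yl)-9-borabicyclo[3.3.1]nonane | CC(=O)O[C@H]1CC(C)(C)C2=C(OCC)CC(C)=C(CCB3C4CCCC3CCC4)[C@@]2(C)C1 | intermediate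
15 | 2α-acetoxy-15-(tert-butyldiphenylsilyloxy)-6-ethoxylabda-5,8,13E-triene | CC(=O)O[C@H]1CC(C)(C)C2=C(OCC)CC(C)=C(CC/C(C)=C/CO[Si](c3ccccc3)(c3ccccc3)C(C)(C)C)[C@@]2(C)C1 | intermediate
16 | 2α-acetoxy-15-(tert-butyldiphenylsilyloxy)labda-8,13E-dien-6-one | CC(=O)O[C@H]1CC(C)(C)[C@@H]2C(=O)CC(C)=C(CC/C(C)=C/CO[Si](c3ccccc3)(c3ccccc3)C(C)(C)C)[C@@]2(C)C1 | intermediate
17 | sodium dienolate of 16 (C6 oxido, C6=C7) | CC(=O)O[C@H]1CC(C)(C)[C@@H]2C([O-])=CC(C)=C(CC/C(C)=C/CO[Si](c3ccccc3)(c3ccccc3)C(C)(C)C)[C@@]2(C)C1.[Na+] | intermediate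
18 | 2α-acetoxy-15-(tert-butyldiphenylsilyloxy)-7α-hydroxylabda-8,13E-dien-6-one | CC(=O)O[C@H]1CC(C)(C)[C@@H]2C(=O)[C@@H](O)C(C)=C(CC/C(C)=C/CO[Si](c3ccccc3)(c3ccccc3)C(C)(C)C)[C@@]2(C)C1 | intermediate
19 | 2α-acetoxy-15-(tert-butyldiphenylsilyloxy)labda-8,13E-diene-6β,7α-diol | CC(=O)O[C@H]1CC(C)(C)[C@@H]2[C@H](O)[C@@H](O)C(C)=C(CC/C(C)=C/CO[Si](c3ccccc3)(c3ccccc3)C(C)(C)C)[C@@]2(C)C1 | intermediate
20 | 2α,7α-diacetoxy-15-(tert-butyldiphenylsilyloxy)labda-8,13E-dien-6β-ol | CC(=O)O[C@H]1CC(C)(C)[C@@H]2[C@H](O)[C@@H](OC(C)=O)C(C)=C(CC/C(C)=C/CO[Si](c3ccccc3)(c3ccccc3)C(C)(C)C)[C@@]2(C)C1 | intermediate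
21 | 2α,7α-diacetoxy-15-(tert-butyldiphenylsilyloxy)-6β-(3-methylbutanoyloxy)labda-8,13E-diene | CC(=O)O[C@H]1CC(C)(C)[C@@H]2[C@H](OC(=O)CC(C)C)[C@@H](OC(C)=O)C(C)=C(CC/C(C)=C/CO[Si](c3ccccc3)(c3ccccc3)C(C)(C)C)[C@@]2(C)C1 | intermediate
22 | 2α,7α-diacetoxy-6β-(3-methylbutanoyloxy)labda-8,13E-dien-15-ol (CNP0257091.1) | CC(=O)O[C@H]1CC(C)(C)[C@@H]2[C@H](OC(=O)CC(C)C)[C@@H](OC(C)=O)C(C)=C(CC/C(C)=C/CO)[C@@]2(C)C1 | target

**Step count and risks**

Total step count: 14. Longest linear sequence: 11 steps (1, 2, 3, 5, 8, 9, 10, 11, 12, 13, 14 from compound 1).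

Steps most likely to fail:

1. Step 5 (Proposed new method). What may go wrong: reductive elimination at the fully substituted C10 allyl terminus may be too slow, so that β-hydride loss from the nickelacycle or oligomerisation of the enyne takes over and conversion stays low. Fallback with known chemistry, setting out from 5 and 10 and returning at 9: but-2-yn-1-ol 10 is oxidised with MnO2 in CH2Cl2 to but-2-ynal F1. F1 is heated with diene 5 in toluene at about 100 °C (sealed tube, radical inhibitor) in a thermal Diels–Alder reaction. The donor ethoxy group and the acceptor formyl group pair C7 with the methyl-bearing alkyne carbon, and the same ring A face control should apply, giving 2α-acetoxy-6-ethoxy-12,13,14,15,16-pentanorlabda-5,8-dien-11-al F2. Wittig methylenation of F2 (methyltriphenylphosphonium bromide, potassium tert-butoxide, THF, 0 °C) then gives 9.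

2. Step 10. What may go wrong: competing deprotonation of the C2 acetate, addition of the enolate to the sulfonimine by-product, over-oxidation, or insufficient α-face selectivity at C7. Fallback, setting out from 16 and returning at 18: soft enolisation of 16 (Me3SiOTf, Et3N, CH2Cl2, 0 °C), which spares the acetate, gives the 6-trimethylsilyloxy-labda-6,8,13E-triene silyl dienol ether F3. Rubottom oxidation with dimethyldioxirane (1.0 equiv, acetone/CH2Cl2, −78 °C; the silyl dienol ether should react far faster than the side-chain alkene) gives the 7α-trimethylsilyloxy ketone F4. Aqueous citric acid in THF then cleaves the trimethylsilyl ether to 18.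

3. Step 13. What may go wrong: incomplete acylation of the hindered axial 6β-hydroxyl, or elimination of the allylic 7α-acetate under forcing conditions. Fallback, setting out from 20 and returning at 21: instead of nucleophilic catalysis on the neutral alcohol, 20 is deprotonated at −78 °C with LiN(SiMe3)2 (1.05 equiv, THF) to the lithium 6β-alkoxide F5. F5 is quenched at low temperature with 3-methylbutanoyl chloride to give 21.

**Further compounds**

F1 | step 5 | but-2-ynal | CC#CC=O
F2 | step 5 | 2α-acetoxy-6-ethoxy-12,13,14,15,16-pentanorlabda-5,8-dien-11-al | CC(=O)O[C@H]1CC(C)(C)C2=C(OCC)CC(C)=C(C=O)[C@@]2(C)C1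
F3 | step 10 | 2α-acetoxy-15-(tert-butyldiphenylsilyloxy)-6-(trimethylsilyloxy)labda-6,8,13E-triene | CC(=O)O[C@H]1CC(C)(C)[C@@H]2C(O[Si](C)(C)C)=CC(C)=C(CC/C(C)=C/CO[Si](c3ccccc3)(c3ccccc3)C(C)(C)C)[C@@]2(C)C1
F4 | step 10 | 2α-acetoxy-15-(tert-butyldiphenylsilyloxy)-7α-(trimethylsilyloxy)labda-8,13E-dien-6-one | CC(=O)O[C@H]1CC(C)(C)[C@@H]2C(=O)[C@@H](O[Si](C)(C)C)C(C)=C(CC/C(C)=C/CO[Si](c3ccccc3)(c3ccccc3)C(C)(C)C)[C@@]2(C)C1
F5 | step 13 | lithium 6β-alkoxide of 20 | CC(=O)O[C@H]1CC(C)(C)[C@@H]2[C@H]([O-])[C@@H](OC(C)=O)C(C)=C(CC/C(C)=C/CO[Si](c3ccccc3)(c3ccccc3)C(C)(C)C)[C@@]2(C)C1.[Li+]
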